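**Plan**

1. Target: an unbranched C23 acyl chain carried as its 2-phenylethyl ester. There is no stereocentre, and the only ring is the phenyl ring of the alcohol part.
2. Cut 1 is C12–C13 of the acyl chain, a bond between two unactivated CH2 groups. It is cut into two primary radicals, each traced back to a carboxylic acid one carbon longer: dodecanoic acid (C13–C23) and 2-phenylethyl hydrogen tridecanedioate (C1–C12). The two CO2H groups are the activating groups and leave as CO2 in the coupling itself.
3. Cut 2 takes the free CO2H of the half-ester back to the C13=C14 alkene of 2-phenylethyl erucate, so the two ends of the C13 diacid never have to be told apart. Cut 3 is the acyl–O bond, to erucic acid and 2-phenylethanol.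
4. Forward: esterification, ozonolysis with oxidative work-up, then crossed Kolbe electrolysis. The chain is joined in the last step and no ring is formed.
5. Enabling feature: C12 and C13 are CH2 groups flanked only by CH2 (C11 and C14) inside the (CH2)21 run. The derived radicals are therefore primary, unbranched at the alpha carbon and remote from the ester carbon C1 (eleven carbons away) and from the phenyl ring, which is the case in which anodic decarboxylative coupling works best.
6. Stereochemistry: none to set. The Z alkene of erucic acid is consumed in step 2.

Key step: step 3

Remark: erucic acid free of other monoenoic acids (99% grade) is assumed, because homologous or positional isomers would give homologous half-esters in step 2.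

**Route**

Step 1
Reactants: 1 erucic acid, (Z)-docos-13-enoic acid; 2 2-phenylethanol (1.1 equiv)
Product: 3 2-phenylethyl (Z)-docos-13-enoate
Conditions: DCC (1.1 equiv), DMAP (0.1 equiv), CH2Cl2, 0 °C to rt
Reagents that add atoms: none
Why: Steglich esterification, in which DMAP-catalysed acyl transfer from the O-acylisourea to the unhindered primary alcohol proceeds under neutral conditions at room temperature, so the position of the C13=C14 double bond (which fixes the chain length of 5) should stay untouched.

Step 2
Reactants: 3 2-phenylethyl (Z)-docos-13-enoate
Product: 5 13-oxo-13-(2-phenylethoxy)tridecanoic acid, via secondary ozonide 4 (not isolated)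
Conditions: O3/O2, CH2Cl2, −78 °C (Sudan Red 7B end point), N2 purge; then HCO2H, 30% H2O2, 45 °C
Reagents that add atoms: ozone, [O-][O+]=O; hydrogen peroxide, OO
Why: Ozonolysis with oxidative work-up, in which ozone should add as a 1,3-dipole only to the C13=C14 alkene (it reacts far faster than the monoalkylbenzene ring, hence the dye end point) and performic acid formed in the work-up should cleave ozonide 4 to the two acids, as in the known conversion of alkyl oleates into alkyl hydrogen azelates; the volatile co-product nonanoic acid is removed by short-path distillation or by crystallising 5 from hexane.

Step 3
Reactants: 5 13-oxo-13-(2-phenylethoxy)tridecanoic acid; 6 dodecanoic acid (5 equiv)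
Product: 9 2-phenylethyl tricosanoate, via undecyl radical 7 (not isolated), via 12-oxo-12-(2-phenylethoxy)dodecyl radical 8 (not isolated)
Conditions: smooth Pt anode and cathode, undivided cell, KOH (5 mol% of total CO2H), MeOH, 50 °C, constant current ca. 0.25 A cm−2, stopped when 5 is consumed and the electrolyte is still weakly acidic
Reagents that add atoms: none
Why: One-electron oxidation of the deprotonated acids 5 and 6 at the smooth platinum anode at high current density, with loss of CO2, should give the primary radicals 7 and 8 side by side in the anode layer, where combination of the radical carbon of 7 with that of 8 forms the C12–C13 bond of the tricosanoyl chain. The closest known reaction type is the crossed Kolbe electrolysis of a fatty acid with an alkyl hydrogen alkanedioate, the classical anodic chain extension of fatty acids; the two carbons joined are of like polarity, each arising from a carboxylate. No ring is closed and no stereocentre is formed. The step needs cross-coupling over homo-coupling and radical coupling over further oxidation to the cation (Hofer–Moest pathway): the first is secured by the fivefold excess of the cheap acid 6, so that 8 should meet 7 far more often than a second 8 and the main by-product is docosane, which is non-polar and is eluted with hexane from silica ahead of 9; the second is secured by the CH2 groups alpha to both carboxyls, which give unstabilised primary radicals, and by the weakly acidic electrolyte on smooth Pt. The ester carbonyl lies eleven carbons from the radical centre of 8 and the phenyl ring lies beyond the ester oxygen, so neither should interfere, and as long as free acid remains in excess no methoxide builds up that could exchange the 2-phenylethyl ester.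

**Compound list**

1 | erucic acid, (Z)-docos-13-enoic acid | CCCCCCCC/C=C\CCCCCCCCCCCC(=O)O | starting material
2 | 2-phenylethanol | OCCc1ccccc1 | starting material
3 | 2-phenylethyl (Z)-docos-13-enoate | CCCCCCCC/C=C\CCCCCCCCCCCC(=O)OCCc1ccccc1 | intermediate
4 | 2-phenylethyl 12-(5-octyl-1,2,4-trioxolan-3-yl)dodecanoate (secondary ozonide, cis/trans mixture, not isolated) | CCCCCCCCC1OOC(CCCCCCCCCCCC(=O)OCCc2ccccc2)O1 | intermediate
5 | 13-oxo-13-(2-phenylethoxy)tridecanoic acid (2-phenylethyl hydrogen tridecanedioate) | OC(=O)CCCCCCCCCCCC(=O)OCCc1ccccc1 | intermediate
6 | dodecanoic acid | CCCCCCCCCCCC(=O)O | starting material
7 | undecyl radical (not isolated) | [CH2]CCCCCCCCCC | intermediate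
8 | 12-oxo-12-(2-phenylethoxy)dodecyl radical (not isolated) | [CH2]CCCCCCCCCCC(=O)OCCc1ccccc1 | intermediate
9 | 2-phenylethyl tricosanoate | CCCCCCCCCCCCCCCCCCCCCCC(=O)OCCc1ccccc1 | target

**Step count and risks**

Total step count: 3. Longest linear sequence: 3 steps (1 → 3 → 5 → 9); 2 and 6 enter as purchased materials.

Steps most likely to fail, riskiest first:

Step 3. The coupling may be eroded by statistical homo-coupling, by passivation of the anode under a waxy product film, by further oxidation of the radicals to cations, by alkoxy exchange of the ester with methanol if the electrolyte turns alkaline, or by anodic attack on the phenyl ring. The fallback sets out from 2 and comes back to the route at 9. Compound 2 would be esterified with commercial 12-bromododecanoic acid (OC(=O)CCCCCCCCCCCBr) under TsOH catalysis in refluxing toluene with azeotropic removal of water, to give 2-phenylethyl 12-bromododecanoate F1. Undecylmagnesium bromide F2, made from commercial 1-bromoundecane (CCCCCCCCCCCBr) and magnesium in THF, would then be added slowly to F1 with Li2CuCl4 (3 mol%) in THF/NMP at −20 to 0 °C. This copper-catalysed alkyl–alkyl Grignard cross-coupling should be faster than addition to the ester at that temperature and forms the same C12–C13 bond, giving 9.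

Step 2. Over-ozonation may attack the phenyl ring if the end point is missed, oxidation of the aldehyde stage may stay incomplete, the 2-phenylethyl ester may be partly cleaved by acidolysis in warm formic acid, and incomplete removal of the C9 acid would carry a second coupling partner into step 3. The fallback sets out from 2 and comes back to the route at 5. Commercial tridecanedioic acid (OC(=O)CCCCCCCCCCCC(=O)O), used in threefold excess, would be half-esterified directly with 2 (TsOH cat., toluene, reflux, water separator). The excess of diacid biases the statistics towards the monoester, unreacted diacid crystallises from the cold toluene and is reused, and 5 is separated from the small amount of diester on silica. This fallback makes no new compound (F0).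

Step 1. Conversion may be lowered by O-to-N acyl migration in the O-acylisourea, and traces of the urea may be carried into the ozonolysis. The fallback sets out from 1 and comes back to the route at 3. Compound 1 would be converted with Cs2CO3 (1 equiv) in DMF into caesium (Z)-docos-13-enoate F3, which would be O-alkylated with (2-bromoethyl)benzene (BrCCc1ccccc1) at 40 °C. The ester C–O bond is then formed on the alkyl side by SN2 without any carbodiimide, and the weakly basic carboxylate should favour substitution over elimination to styrene.

**Further compounds**

F1 | step 3 | 2-phenylethyl 12-bromododecanoate | BrCCCCCCCCCCCC(=O)OCCc1ccccc1
F2 | step 3 | undecylmagnesium bromide | CCCCCCCCCCC[Mg]Br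
F0 | step 2 | none | none
F3 | step 1 | caesium (Z)-docos-13-enoate | CCCCCCCC/C=C\CCCCCCCCCCCC(=O)[O-].[Cs+]
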